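**Plan**
- Retrosynthesis: the four C–Br bonds are cut first. C2–Br and C5–Br go back to carboxylic acids (ipso-bromodecarboxylation); C3–Br and C4–Br go back to C–H and, one stage earlier, to enol C–O bonds removed via triflates.
- The ring is then cut at C2–C3 and C4–C5. The pyrrole (the only ring) has a mirror plane through N1 and the midpoint of C3–C4, so it divides into a C2–N1–C5 piece (N-methyliminodiacetate) and a C3–C4 piece (oxalate).
- Forward: esterification of N-methyliminodiacetic acid; closure of the pyrrole ring in one double Claisen condensation with dimethyl oxalate; bis-triflation; reductive removal of both triflates; saponification; fourfold bromination with loss of two CO2.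
- Stereochemistry: the target is planar and achiral, so no stereocentre has to be set; the single sp3 centre of the open-chain intermediate disappears on aromatisation.

Key step: step 2

Remark: ammonium, enolate and carboxylate salts that exist only until the aqueous work-up of steps 1, 2 and 5 are treated as the neutral compounds they become, and in the twofold reactions of the mirror-symmetric intermediates (steps 3–6) the half-converted species are taken to react on and are not numbered.

Step 1
Reactants: 1 N-methyliminodiacetic acid; 2 methanol (reagent and solvent)
Product: 3 dimethyl N-methyliminodiacetate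
Conditions: SOCl2 (2.5 equiv), MeOH, 0 °C to reflux; aq. NaHCO3 work-up
Reagents that add atoms: methanol (2), CO
Why: Fischer esterification driven by HCl generated in situ from SOCl2 and methanol, the standard way to esterify amino acids, in which the protonated tertiary amine stays inert and is freed by the bicarbonate wash.

Step 2
Reactants: 3 dimethyl N-methyliminodiacetate; 4 dimethyl oxalate
Product: 6 dimethyl 3,4-dihydroxy-1-methyl-1H-pyrrole-2,5-dicarboxylate, via open-chain oxalyl adduct 5 (not isolated)
Conditions: NaOMe (2.5 equiv), MeOH, reflux; then aq. HCl, 0 °C
Reagents that add atoms: none
Why: Methoxide forms the ester enolate at one N–CH2 carbon of 3, which adds to an ester carbonyl of 4 and expels methoxide (crossed Claisen condensation, bond C2–C3) to give 5 as its stabilised enolate. The enolate of the second N–CH2 ester then attacks the remaining oxalyl ester carbonyl in a 5-exo-trig Dieckmann-type acyl substitution that forms C4–C5 and closes the pyrrole ring, and the cyclic 3,4-diketone enolises twice to the aromatic diol. This is the Hinsberg pyrrole synthesis, established for N-alkyl- and N-benzyliminodiacetates with oxalate esters. No stereocentre is created, since the sp3 carbon of 5 becomes sp2 on aromatisation. The step needs ring closure to win over intermolecular acylation and needs clean C-acylation; the five-membered transition state, the non-enolisable oxalate, the matched methyl esters and methoxide (ester exchange is degenerate) and the irreversible twofold deprotonation of 6, which leaves the equilibria as a sparingly soluble sodium salt until the acid quench, should secure both.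

Step 3
Reactants: 6 dimethyl 3,4-dihydroxy-1-methyl-1H-pyrrole-2,5-dicarboxylate
Product: 7 dimethyl 1-methyl-3,4-bis(trifluoromethanesulfonyloxy)-1H-pyrrole-2,5-dicarboxylate
Conditions: Tf2O (2.5 equiv), pyridine, CH2Cl2, 0 °C to rt
Reagents that add atoms: trifluoromethanesulfonic anhydride, O=S(=O)(OS(=O)(=O)C(F)(F)F)C(F)(F)F
Why: O-sulfonylation of the two acidic enolic hydroxyl groups (aryl triflate formation), in which the flanking esters keep the ring too electron-poor for C-sulfonylation or oxidation; bis-triflates of this pyrrole type are known cross-coupling partners.

Step 4
Reactants: 7 dimethyl 1-methyl-3,4-bis(trifluoromethanesulfonyloxy)-1H-pyrrole-2,5-dicarboxylate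
Product: 8 dimethyl 1-methyl-1H-pyrrole-2,5-dicarboxylate
Conditions: Pd(OAc)2 (10 mol%), 1,3-bis(diphenylphosphino)propane (12 mol%), HCO2H, Et3N, DMF, 80 °C
Reagents that add atoms: none
Why: Palladium-catalysed formate transfer hydrogenolysis of aryl triflates, in which zerovalent palladium formed in situ inserts into each C–OTf bond, formate replaces triflate on divalent palladium and loses CO2 to give a palladium hydride, and C–H reductive elimination follows, while the methyl esters and the N-methyl group stay untouched.

Step 5
Reactants: 8 dimethyl 1-methyl-1H-pyrrole-2,5-dicarboxylate
Product: 9 1-methyl-1H-pyrrole-2,5-dicarboxylic acid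
Conditions: LiOH (5 equiv), THF/MeOH/H2O, 50 °C; then aq. HCl to pH 2, 0 °C
Reagents that add atoms: lithium hydroxide, [Li+].[OH-]
Why: Saponification (acyl–oxygen ester hydrolysis) of both methyl esters, with acidification in the cold so that the pyrrole-2-carboxylic acid groups are not lost by acid-promoted protodecarboxylation.

Step 6
Reactants: 9 1-methyl-1H-pyrrole-2,5-dicarboxylic acid
Product: 10 2,3,4,5-tetrabromo-1-methyl-1H-pyrrole
Conditions: NBS (4.4 equiv), LiOAc (20 mol%), DMF, 0 °C to rt, dark
Reagents that add atoms: N-bromosuccinimide, O=C1CCC(=O)N1Br
Why: Electrophilic bromination of the pyrrole, in which C3 and C4 react by ordinary aromatic substitution and the carboxyl-bearing C2 and C5 by ipso attack and loss of CO2 (Hunsdiecker-type bromodecarboxylation of pyrrole-2-carboxylic acids, helped by catalytic carboxylate formation), so that every order of the four events converges on 10.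

**Compound list**
1 | N-methyliminodiacetic acid | CN(CC(=O)O)CC(=O)O | starting material
2 | methanol | CO | starting material
3 | dimethyl N-methyliminodiacetate | COC(=O)CN(C)CC(=O)OC | intermediate
4 | dimethyl oxalate | COC(=O)C(=O)OC | starting material
5 | dimethyl 2-[(2-methoxy-2-oxoethyl)(methyl)amino]-3-oxobutanedioate (open-chain oxalyl adduct; racemic, configurationally labile, present as its sodium enolate) | COC(=O)CN(C)C(C(=O)OC)C(=O)C(=O)OC | intermediate
6 | dimethyl 3,4-dihydroxy-1-methyl-1H-pyrrole-2,5-dicarboxylate | COC(=O)c1c(O)c(O)c(C(=O)OC)n1C | intermediate
7 | dimethyl 1-methyl-3,4-bis(trifluoromethanesulfonyloxy)-1H-pyrrole-2,5-dicarboxylate | COC(=O)c1c(OS(=O)(=O)C(F)(F)F)c(OS(=O)(=O)C(F)(F)F)c(C(=O)OC)n1C | intermediate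
8 | dimethyl 1-methyl-1H-pyrrole-2,5-dicarboxylate | COC(=O)c1ccc(C(=O)OC)n1C | intermediate
9 | 1-methyl-1H-pyrrole-2,5-dicarboxylic acid | Cn1c(C(=O)O)ccc1C(=O)O | intermediate
10 | 2,3,4,5-tetrabromo-1-methyl-1H-pyrrole | Cn1c(Br)c(Br)c(Br)c1Br | target

**Step count**
Total steps: 6. Longest linear sequence: 6 steps (1 to 10).

**Steps most likely to fail**

Step 4. Formate or triethylamine may attack sulfur of the electron-poor triflate (S–O cleavage) and return the hydroxyl group. The second C–OTf bond may also react too slowly once the first reduction has made the ring more electron-rich, so that the reduction stalls halfway. The fallback sets out from bis-triflate 7 and exchanges both triflates directly for bromide, with no hydride source or amine present. The conditions are the palladium-catalysed triflate-to-bromide exchange (Pd2(dba)3, t-BuBrettPhos, KBr, KF, 1,4-dioxane, 130 °C), which should give dimethyl 3,4-dibromo-1-methyl-1H-pyrrole-2,5-dicarboxylate F1. Saponification and cold acidification as in step 5 should give 3,4-dibromo-1-methyl-1H-pyrrole-2,5-dicarboxylic acid F2. NBS (2.2 equiv) with catalytic LiOAc in DMF then replaces the two carboxyl groups by bromine, and the fallback comes back to the route at target 10.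

Step 6. Excess NBS may oxidise the electron-rich, partly brominated ring (ring degradation towards bromomaleimide-type products) while the last ipso-substitution on the deactivated ring lags, so that conversion stays incomplete or material is lost. The fallback sets out from diacid 9 and separates the two tasks. Thermal protodecarboxylation (ethanolamine, about 170 °C, with distillation of the volatile product) should give 1-methyl-1H-pyrrole F3. Exhaustive bromination with NBS (4.0 equiv) in THF from −78 °C to room temperature, the usual way to perbrominate N-alkylpyrroles, comes back to the route at target 10.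

Step 2. Intermolecular acylation of the enolate of 5 by further oxalate may outrun the ring closure and give oligomers, or traces of hydroxide may saponify the esters and halt the condensation at the open-chain stage. The fallback sets out from diester 3 and carries the C3–C4 unit at the aldehyde oxidation level. Condensation with glyoxal (trimer dihydrate) and NaOMe in MeOH, the aldol variant of the Hinsberg synthesis, closes the same two bonds and aromatises by loss of water. Its Stobbe-type course should give the half-ester 5-(methoxycarbonyl)-1-methyl-1H-pyrrole-2-carboxylic acid F4 after acidification. Saponification of F4 under the conditions of step 5 comes back to the route at diacid 9, so that 6, 7 and 8 are bypassed. Glyoxal is kept in reserve because, unlike oxalate, it oligomerises and disproportionates under alkoxide.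

**Further compounds**
F1 | step 4 | dimethyl 3,4-dibromo-1-methyl-1H-pyrrole-2,5-dicarboxylate | COC(=O)c1c(Br)c(Br)c(C(=O)OC)n1C
F2 | step 4 | 3,4-dibromo-1-methyl-1H-pyrrole-2,5-dicarboxylic acid | Cn1c(C(=O)O)c(Br)c(Br)c1C(=O)O
F3 | step 6 | 1-methyl-1H-pyrrole | Cn1cccc1
F4 | step 2 | 5-(methoxycarbonyl)-1-methyl-1H-pyrrole-2-carboxylic acid | COC(=O)c1ccc(C(=O)O)n1C
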